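**Retrosynthetic overview**
- Both isobutyrates go on last: target ⇒ triol (two primary OH, one tertiary OH) + isobutyryl chloride.
- Cyclohexenone ⇒ 3-substituted cyclobutanone + propargyl silyl ether, by a two-carbon ring expansion: nickel-catalysed alkyne insertion into one of the two diastereotopic C(=O)–CH2 bonds. This sets C5 and brings in C2, C3 and the CH2O carbon.
- 1,1-Disubstituted/E skipped diene ⇒ 3-ethynylcyclobutanone + (R)-2-methylpent-4-ene-1,2-diol, by ruthenium-catalysed alkene–alkyne coupling.
- The diol ⇒ (S)-2-methylglycidol + vinyl Grignard; the tertiary carbinol comes from the bought epoxide.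
- Ring order: the four-membered ring is bought; the only ring of the target (six-membered) is made from it in the third of four steps.

Assumption: 3-ethynylcyclobutan-1-one is taken as a purchasable catalogue building block, and the antipode of the carbene ligand that gives (5R) is fixed by a first screen of both antipodes.

**Step 1**
Reactants: 1 (S)-2-methylglycidol, [(2S)-2-methyloxiran-2-yl]methanol; 2 vinylmagnesium bromide
Product: 3 (2R)-2-methylpent-4-ene-1,2-diol
Conditions: 2 (3.0 equiv), CuBr·SMe2 (10 mol%), THF, −30 → 0 °C; then 1 M HCl, 0 °C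
Reagents that add atoms: vinylmagnesium bromide (2), C=C[Mg]Br
Why: Copper-catalysed Grignard opening of a 2,2-disubstituted epoxide is an SN2 attack at the unsubstituted CH2 (the first equivalent only deprotonates the OH), so no bond at the quaternary carbinol carbon is touched and its configuration is carried over unchanged (the descriptor changes from S to R only through CIP priorities).

**Step 2**
Reactants: 3 (2R)-2-methylpent-4-ene-1,2-diol; 4 3-ethynylcyclobutan-1-one
Product: 5 3-[(4E,6R)-6,7-dihydroxy-6-methylhepta-1,4-dien-2-yl]cyclobutan-1-one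
Conditions: 4 (1.2 equiv), [CpRu(MeCN)3]PF6 (5 mol%), acetone, 23 °C
Reagents that add atoms: none
Why: Ruthenium-catalysed alkene–alkyne coupling (formal Alder-ene reaction by way of a ruthenacyclopentene, β-hydride elimination at the only allylic CH2 of 3 and reductive elimination) joins the alkene terminus to the internal alkyne carbon, giving the branched 1,4-diene with the new disubstituted alkene E; the ketone and free hydroxyls are tolerated and no stereocentre is touched.

**Step 3**
Reactants: 5 3-[(4E,6R)-6,7-dihydroxy-6-methylhepta-1,4-dien-2-yl]cyclobutan-1-one; 6 trimethyl(prop-2-yn-1-yloxy)silane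
Product: 9 (5R)-5-[(4E,6R)-6,7-dihydroxy-6-methylhepta-1,4-dien-2-yl]-2-(hydroxymethyl)cyclohex-2-en-1-one, via primary silyl ether 7 (not isolated), via bis-silyl ether enone 8 (not isolated)
Conditions: N,O-bis(trimethylsilyl)acetamide (1.1 equiv), toluene, 23 °C, 30 min; then Ni(cod)2 (10 mol%), L* (12 mol%), 6 (2.0 equiv, syringe pump, 4 h), toluene, 60 °C; then MeOH, citric acid (10 mol%), 23 °C. L* = free C2-symmetric carbene 1,3-bis[2,6-bis(1-phenylethyl)-4-methylphenyl]imidazol-2-ylidene (all four stereocentres alike), of the appropriate handedness to give (5R).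
Reagents that add atoms: trimethyl(prop-2-yn-1-yloxy)silane (6), C#CCO[Si](C)(C)C; N,O-bis(trimethylsilyl)acetamide, CC(=N[Si](C)(C)C)O[Si](C)(C)C (its silyl group is carried only by 7 and 8 and is gone in 9)
Why: Proposed new method: a diastereoselective, intermolecular two-carbon ring expansion of a 3-monosubstituted cyclobutanone with a terminal propargylic alkyne on zerovalent nickel bearing a bulky chiral carbene — oxidative cyclisation of C=O and alkyne gives a spiro oxanickelacyclopentene in which the large ligand pushes the CH2OSiMe3-bearing alkyne carbon onto the carbonyl carbon (the large-ligand regiochemistry known from carbene–nickel aldehyde/alkyne couplings), the C2-symmetric pocket then selects one of the two diastereotopic ring CH2 groups in the strain-driven β-carbon elimination to the seven-membered nickelacycle, and C(sp3)–C(sp2) reductive elimination closes the 2-substituted cyclohex-2-enone and fixes C5 as R; the closest known reaction types are the racemic Ni(cod)2/PCy3-catalysed insertion of internal alkynes into cyclobutanones and the phosphoramidite–nickel enantioselective intramolecular alkene insertion into 3-substituted cyclobutanones.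

**Step 4**
Reactants: 9 (5R)-5-[(4E,6R)-6,7-dihydroxy-6-methylhepta-1,4-dien-2-yl]-2-(hydroxymethyl)cyclohex-2-en-1-one; 10 isobutyryl chloride (2-methylpropanoyl chloride)
Product: 11 CNP0536801.1, (5R)-5-[(4E,6R)-6-hydroxy-6-methyl-7-(2-methylpropanoyloxy)hepta-1,4-dien-2-yl]-2-[(2-methylpropanoyloxy)methyl]cyclohex-2-en-1-one
Conditions: 10 (2.3 equiv), 2,4,6-collidine (4 equiv), CH2Cl2, −40 → 0 °C
Reagents that add atoms: isobutyryl chloride (10), CC(C)C(Cl)=O
Why: Base-mediated O-acylation with an acid chloride discriminates sterically, so the two primary hydroxyls react while the tertiary allylic hydroxyl does not without an acyl-transfer catalyst, and non-nucleophilic collidine avoids substitution of the new allylic ester beside the enone; no stereocentre is touched.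

**Compound list**
1 | (S)-2-methylglycidol, [(2S)-2-methyloxiran-2-yl]methanol | C[C@]1(CO)CO1 | starting material
2 | vinylmagnesium bromide | C=C[Mg]Br | starting material
3 | (2R)-2-methylpent-4-ene-1,2-diol | C=CC[C@@](C)(O)CO | intermediate
4 | 3-ethynylcyclobutan-1-one | C#CC1CC(=O)C1 | starting material
5 | 3-[(4E,6R)-6,7-dihydroxy-6-methylhepta-1,4-dien-2-yl]cyclobutan-1-one | C=C(C/C=C/[C@@](C)(O)CO)C1CC(=O)C1 | intermediate
6 | trimethyl(prop-2-yn-1-yloxy)silane | C#CCO[Si](C)(C)C | starting material
7 | 3-[(4E,6R)-6-hydroxy-6-methyl-7-(trimethylsilyloxy)hepta-1,4-dien-2-yl]cyclobutan-1-one (primary silyl ether) | C=C(C/C=C/[C@@](C)(O)CO[Si](C)(C)C)C1CC(=O)C1 | intermediate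
8 | (5R)-5-[(4E,6R)-6-hydroxy-6-methyl-7-(trimethylsilyloxy)hepta-1,4-dien-2-yl]-2-[(trimethylsilyloxy)methyl]cyclohex-2-en-1-one (bis-silyl ether enone) | C=C(C/C=C/[C@@](C)(O)CO[Si](C)(C)C)[C@@H]1CC=C(CO[Si](C)(C)C)C(=O)C1 | intermediate
9 | (5R)-5-[(4E,6R)-6,7-dihydroxy-6-methylhepta-1,4-dien-2-yl]-2-(hydroxymethyl)cyclohex-2-en-1-one | C=C(C/C=C/[C@@](C)(O)CO)[C@@H]1CC=C(CO)C(=O)C1 | intermediate
10 | isobutyryl chloride (2-methylpropanoyl chloride) | CC(C)C(Cl)=O | starting material
11 | CNP0536801.1, (5R)-5-[(4E,6R)-6-hydroxy-6-methyl-7-(2-methylpropanoyloxy)hepta-1,4-dien-2-yl]-2-[(2-methylpropanoyloxy)methyl]cyclohex-2-en-1-one | C=C(C/C=C/[C@@](C)(O)COC(=O)C(C)C)[C@@H]1CC=C(COC(=O)C(C)C)C(=O)C1 | target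

**Step count and risks**
Total step count: 4. Longest linear sequence: 4 (1 → 3 → 5 → 9 → 11).

Steps most likely to fail:

1. Step 3 (the proposed new ring expansion). The risks are the wrong alkyne orientation (3- instead of 2-substituted enone), alkyne oligomerisation on nickel, incomplete discrimination of the diastereotopic C–C bonds (the C5 epimer is a diastereomer, so the ratio can be read directly by NMR or HPLC), and nickel hydride isomerisation of the skipped diene. The fallback uses known chemistry only; it sets out from 3 and comes back to the route at 9. Rhodium-catalysed asymmetric conjugate alkynylation of bought cyclohex-2-en-1-one with (triisopropylsilyl)acetylene ([Rh(OAc)(C2H4)2]2, the DTBM-SEGPHOS antipode that gives the R adduct, dioxane, 80 °C) gives (3R)-3-[(triisopropylsilyl)ethynyl]cyclohexan-1-one F1. Aerobic dehydrogenation on the side away from the substituent (Pd(OCOCF3)2, DMSO, O2, AcOH, 80 °C) gives (5R)-5-[(triisopropylsilyl)ethynyl]cyclohex-2-en-1-one F2. Morita–Baylis–Hillman hydroxymethylation (aqueous formaldehyde, DMAP, THF/H2O) gives (5R)-2-(hydroxymethyl)-5-[(triisopropylsilyl)ethynyl]cyclohex-2-en-1-one F3. Buffered desilylation (Bu4NF, AcOH, THF, 0 °C) gives (5R)-5-ethynyl-2-(hydroxymethyl)cyclohex-2-en-1-one F4. The ruthenium coupling of step 2, run on F4 and 3, then delivers 9.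

2. Step 2 (alkene–alkyne coupling). The risks are the branched/linear ratio with a secondary propargylic carbon and loss of the volatile alkyne. The fallback fixes the regiochemistry by cross-coupling and builds the E-alkene by metathesis; it sets out from 4 and 1 and comes back at 5. Markovnikov hydroiodination of 4 (NaI, Me3SiCl, H2O, MeCN, 23 °C) gives 3-(1-iodoethenyl)cyclobutan-1-one F5. Stille coupling with allyltributylstannane (Pd(PPh3)4, DMF, 60 °C) gives 3-(penta-1,4-dien-2-yl)cyclobutan-1-one F6. In parallel, one-carbon homologation of 1 with dimethylsulfonium methylide (trimethylsulfonium iodide, butyllithium, THF, −10 → 23 °C) gives (2R)-2-methylbut-3-ene-1,2-diol F7. E-selective cross-metathesis of F6 with excess F7 (second-generation Hoveyda–Grubbs catalyst RuCl2(H2IMes)(=CH-C6H4-2-OiPr), CH2Cl2, 40 °C) gives 5.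

3. Step 4 (double acylation). The risks are partial acylation of the tertiary hydroxyl and base- or chloride-induced substitution or elimination of the allylic ester beside the enone. The fallback replaces acid chloride/base chemistry by biocatalytic acyl transfer; it sets out from 9 and comes back at 11. Immobilised Candida antarctica lipase B with vinyl isobutyrate (4 equiv) in tert-butyl methyl ether at 35 °C acylates only the two primary hydroxyls under neutral conditions; it makes no compound that the list does not hold (F0).

**Further compounds**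
F1 | step 3 | (3R)-3-[(triisopropylsilyl)ethynyl]cyclohexan-1-one | CC(C)[Si](C(C)C)(C(C)C)C#C[C@@H]1CCCC(=O)C1
F2 | step 3 | (5R)-5-[(triisopropylsilyl)ethynyl]cyclohex-2-en-1-one | CC(C)[Si](C(C)C)(C(C)C)C#C[C@@H]1CC=CC(=O)C1
F3 | step 3 | (5R)-2-(hydroxymethyl)-5-[(triisopropylsilyl)ethynyl]cyclohex-2-en-1-one | CC(C)[Si](C(C)C)(C(C)C)C#C[C@@H]1CC=C(CO)C(=O)C1
F4 | step 3 | (5R)-5-ethynyl-2-(hydroxymethyl)cyclohex-2-en-1-one | C#C[C@@H]1CC=C(CO)C(=O)C1
F5 | step 2 | 3-(1-iodoethenyl)cyclobutan-1-one | C=C(I)C1CC(=O)C1
F6 | step 2 | 3-(penta-1,4-dien-2-yl)cyclobutan-1-one | C=CCC(=C)C1CC(=O)C1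
F7 | step 2 | (2R)-2-methylbut-3-ene-1,2-diol | C=C[C@@](C)(O)CO
F0 | step 4 | none | none
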